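**Retrosynthetic overview**
1. Target ⇐ bis-tert-butyl-protected diester (one TFA acidolysis); coumarate ester ⇐ primary alcohol + (E)-4-tert-butoxycinnamic acid (Steglich), the acid coming from 4-tert-butoxybenzaldehyde and malonic acid.
2. C5 acrylate arm ⇐ Heck reaction of the 5-bromide with tert-butyl acrylate; bromide ⇐ para-selective NBS bromination of the dihydrobenzofuran.
3. Dihydrofuran ring ⇐ intramolecular Pd-catalysed aryl C–O coupling of a 1-(2-bromophenyl)butan-2-ol, with retention at the carbinol carbon.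
4. Key C–C bond (ring C2 to the side-chain CH(CH3)) ⇐ Evans syn boron aldol of (R)-4-benzyl-3-propionyl-2-oxazolidinone with 2-(2-bromophenyl)acetaldehyde, which sets both stereocentres; LiBH4 then turns the acyl carbon into the CH2O arm.
5. Ring order: only one ring is built (the dihydrofuran ring, closed at O1–C7a after the aldol); both benzene rings are bought.

Assumption: both stereocentres are (S) as read from the SMILES (ring C2 and the side-chain methine), and catalogue items such as the (R)-propionyl oxazolidinone and 4-tert-butoxybenzaldehyde count as commercially available.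

**Route**

Step 1
Reactants: 1 2-(2-bromophenyl)ethan-1-ol
Product: 2 2-(2-bromophenyl)acetaldehyde
Conditions: Dess–Martin periodinane (1.1 equiv), CH2Cl2, 0 °C → rt; filter through silica, use at once
Reagents that add atoms: none
Why: Dess–Martin oxidation stops at the aldehyde under neutral, non-enolising conditions, which suits a labile arylacetaldehyde that is used immediately.

Step 2
Reactants: 2 2-(2-bromophenyl)acetaldehyde, 3 (4R)-4-benzyl-3-propanoyl-1,3-oxazolidin-2-one
Product: 6 (4R)-4-benzyl-3-[(2R,3S)-4-(2-bromophenyl)-3-hydroxy-2-methylbutanoyl]-1,3-oxazolidin-2-one, via (Z)-dibutylboron enolate 4 (not isolated), via dibutylboron aldolate 5 (not isolated)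
Conditions: Bu2BOTf (1.2 equiv), i-Pr2NEt (1.3 equiv), CH2Cl2, 0 °C; then 2, −78 → 0 °C; pH 7 buffer, MeOH, 30% H2O2, 0 °C
Reagents that add atoms: none
Why: Evans syn boron aldol reaction, in which the (Z)-boron enolate reacts through a closed Zimmerman–Traxler chair on the face opposite the benzyl group of the (R)-auxiliary, setting C2 (R, the later side-chain methine) and C3 (S, the later ring C2) syn to each other in one step.

Step 3
Reactants: 6 (4R)-4-benzyl-3-[(2R,3S)-4-(2-bromophenyl)-3-hydroxy-2-methylbutanoyl]-1,3-oxazolidin-2-one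
Product: 7 (2S,3S)-4-(2-bromophenyl)-2-methylbutane-1,3-diol
Conditions: LiBH4 (2 equiv), H2O (1.1 equiv), Et2O, 0 °C
Reagents that add atoms: none
Why: Reductive cleavage of the N-acyloxazolidinone by LiBH4 at the exocyclic carbonyl gives the primary alcohol and returns the auxiliary without touching the aryl bromide or either stereocentre (the 2R→2S change is only a CIP priority change).

Step 4
Reactants: 7 (2S,3S)-4-(2-bromophenyl)-2-methylbutane-1,3-diol
Product: 8 (2S,3S)-1-(2-bromophenyl)-4-[(tert-butyldiphenylsilyl)oxy]-3-methylbutan-2-ol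
Conditions: TBDPSCl (1.05 equiv), imidazole (2 equiv), CH2Cl2, 0 °C → rt
Reagents that add atoms: tert-butyl(chloro)diphenylsilane (TBDPSCl), CC(C)(C)[Si](Cl)(c1ccccc1)c1ccccc1
Why: Silyl ether formation with the bulky chlorosilane is selective for the primary over the hindered secondary hydroxyl, leaving the secondary OH free for ring closure.

Step 5
Reactants: 8 (2S,3S)-1-(2-bromophenyl)-4-[(tert-butyldiphenylsilyl)oxy]-3-methylbutan-2-ol
Product: 9 tert-butyl{(2S)-2-[(2S)-2,3-dihydro-1-benzofuran-2-yl]propoxy}diphenylsilane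
Conditions: Pd(OAc)2 (3 mol %), rac-2-(di-tert-butylphosphino)-1,1'-binaphthyl (4 mol %), Cs2CO3 (1.5 equiv), toluene, 80 °C
Reagents that add atoms: none
Why: Intramolecular Buchwald-type palladium-catalysed aryl etherification closes the five-membered ring by forming the aryl–oxygen bond, so the carbinol C–O bond is never broken and the (S) centre is retained, while the bulky di-tert-butylphosphine ligand favours C–O reductive elimination over β-hydride elimination.

Step 6
Reactants: 9 tert-butyl{(2S)-2-[(2S)-2,3-dihydro-1-benzofuran-2-yl]propoxy}diphenylsilane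
Product: 10 {(2S)-2-[(2S)-5-bromo-2,3-dihydro-1-benzofuran-2-yl]propoxy}(tert-butyl)diphenylsilane
Conditions: NBS (1.05 equiv), MeCN, 0 °C → rt, dark
Reagents that add atoms: N-bromosuccinimide (NBS), O=C1CCC(=O)N1Br
Why: Electrophilic aromatic bromination of the 2,3-dihydrobenzofuran goes para to the ring oxygen (C5), the most activated and least hindered position.

Step 7
Reactants: 10 {(2S)-2-[(2S)-5-bromo-2,3-dihydro-1-benzofuran-2-yl]propoxy}(tert-butyl)diphenylsilane, 11 tert-butyl acrylate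
Product: 12 tert-butyl (2E)-3-[(2S)-2-{(2S)-1-[(tert-butyldiphenylsilyl)oxy]propan-2-yl}-2,3-dihydro-1-benzofuran-5-yl]prop-2-enoate
Conditions: Pd(OAc)2 (5 mol %), P(o-tol)3 (10 mol %), Et3N (2 equiv), DMF, 100 °C
Reagents that add atoms: none
Why: Mizoroki–Heck reaction of the aryl bromide with the acrylate gives the (E)-cinnamate through syn insertion and syn β-hydride elimination.

Step 8
Reactants: 12 tert-butyl (2E)-3-[(2S)-2-{(2S)-1-[(tert-butyldiphenylsilyl)oxy]propan-2-yl}-2,3-dihydro-1-benzofuran-5-yl]prop-2-enoate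
Product: 13 tert-butyl (2E)-3-{(2S)-2-[(2S)-1-hydroxypropan-2-yl]-2,3-dihydro-1-benzofuran-5-yl}prop-2-enoate
Conditions: TBAF (1.5 equiv), AcOH (1.5 equiv), THF, 0 °C → rt
Reagents that add atoms: none
Why: Fluoride-mediated desilylation buffered with acetic acid removes the silyl ether without touching the tert-butyl enoate or the stereocentres.

Step 9
Reactants: 14 4-tert-butoxybenzaldehyde, 15 malonic acid
Product: 17 (2E)-3-(4-tert-butoxyphenyl)prop-2-enoic acid, via arylidenemalonic acid 16 (not isolated)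
Conditions: pyridine, piperidine (0.1 equiv), 90 °C; cold aq. citric acid work-up
Reagents that add atoms: none
Why: Knoevenagel–Doebner condensation, in which the arylidenemalonic acid forms and decarboxylates in hot pyridine to the thermodynamically favoured (E)-cinnamic acid, the aryl tert-butyl ether being stable to base.

Step 10
Reactants: 13 tert-butyl (2E)-3-{(2S)-2-[(2S)-1-hydroxypropan-2-yl]-2,3-dihydro-1-benzofuran-5-yl}prop-2-enoate, 17 (2E)-3-(4-tert-butoxyphenyl)prop-2-enoic acid
Product: 19 (2S)-2-[(2S)-5-{(1E)-3-tert-butoxy-3-oxoprop-1-en-1-yl}-2,3-dihydro-1-benzofuran-2-yl]propyl (2E)-3-(4-tert-butoxyphenyl)prop-2-enoate, via O-acylisourea 18 (not isolated)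
Conditions: DCC (1.2 equiv), DMAP (0.1 equiv), CH2Cl2, 0 °C → rt
Reagents that add atoms: none
Why: Steglich esterification (carbodiimide activation to the O-acylisourea, then DMAP acyl transfer) acylates the unhindered primary alcohol under neutral conditions that leave both tert-butyl groups, both alkenes and the stereocentres alone.

Step 11
Reactants: 19 (2S)-2-[(2S)-5-{(1E)-3-tert-butoxy-3-oxoprop-1-en-1-yl}-2,3-dihydro-1-benzofuran-2-yl]propyl (2E)-3-(4-tert-butoxyphenyl)prop-2-enoate
Product: 20 (2E)-3-{(2S)-2-[(2S)-1-{[(2E)-3-(4-hydroxyphenyl)prop-2-enoyl]oxy}propan-2-yl]-2,3-dihydro-1-benzofuran-5-yl}prop-2-enoic acid (CNP0224846.1)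
Conditions: TFA/CH2Cl2/H2O (10:10:1), 0 °C → rt
Reagents that add atoms: none
Why: Acidolysis cleaves the tert-butyl ester and the aryl tert-butyl ether in one operation by loss of 2-methylpropene (water traps the cation), while the primary coumarate ester, the dihydrobenzofuran and both stereocentres are inert to TFA.

**Compound list**
1 | 2-(2-bromophenyl)ethan-1-ol | OCCc1ccccc1Br | starting material
2 | 2-(2-bromophenyl)acetaldehyde | O=CCc1ccccc1Br | intermediate
3 | (4R)-4-benzyl-3-propanoyl-1,3-oxazolidin-2-one | CCC(=O)N1[C@H](Cc2ccccc2)COC1=O | starting material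
4 | (4R)-4-benzyl-3-[(1Z)-1-[(dibutylboranyl)oxy]prop-1-en-1-yl]-1,3-oxazolidin-2-one ((Z)-dibutylboron enolate) | C/C=C(\OB(CCCC)CCCC)N1[C@H](Cc2ccccc2)COC1=O | intermediate
5 | (4R)-4-benzyl-3-[(2R,3S)-4-(2-bromophenyl)-3-[(dibutylboranyl)oxy]-2-methylbutanoyl]-1,3-oxazolidin-2-one (dibutylboron aldolate) | C[C@H]([C@@H](OB(CCCC)CCCC)Cc1ccccc1Br)C(=O)N1[C@H](Cc2ccccc2)COC1=O | intermediate
6 | (4R)-4-benzyl-3-[(2R,3S)-4-(2-bromophenyl)-3-hydroxy-2-methylbutanoyl]-1,3-oxazolidin-2-one | C[C@H]([C@@H](O)Cc1ccccc1Br)C(=O)N1[C@H](Cc2ccccc2)COC1=O | intermediate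
7 | (2S,3S)-4-(2-bromophenyl)-2-methylbutane-1,3-diol | C[C@@H](CO)[C@@H](O)Cc1ccccc1Br | intermediate
8 | (2S,3S)-1-(2-bromophenyl)-4-[(tert-butyldiphenylsilyl)oxy]-3-methylbutan-2-ol | C[C@@H](CO[Si](c1ccccc1)(c1ccccc1)C(C)(C)C)[C@@H](O)Cc1ccccc1Br | intermediate
9 | tert-butyl{(2S)-2-[(2S)-2,3-dihydro-1-benzofuran-2-yl]propoxy}diphenylsilane | C[C@@H](CO[Si](c1ccccc1)(c1ccccc1)C(C)(C)C)[C@@H]1Cc2ccccc2O1 | intermediate
10 | {(2S)-2-[(2S)-5-bromo-2,3-dihydro-1-benzofuran-2-yl]propoxy}(tert-butyl)diphenylsilane | C[C@@H](CO[Si](c1ccccc1)(c1ccccc1)C(C)(C)C)[C@@H]1Cc2cc(Br)ccc2O1 | intermediate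
11 | tert-butyl acrylate | C=CC(=O)OC(C)(C)C | starting material
12 | tert-butyl (2E)-3-[(2S)-2-{(2S)-1-[(tert-butyldiphenylsilyl)oxy]propan-2-yl}-2,3-dihydro-1-benzofuran-5-yl]prop-2-enoate | C[C@@H](CO[Si](c1ccccc1)(c1ccccc1)C(C)(C)C)[C@@H]1Cc2cc(/C=C/C(=O)OC(C)(C)C)ccc2O1 | intermediate
13 | tert-butyl (2E)-3-{(2S)-2-[(2S)-1-hydroxypropan-2-yl]-2,3-dihydro-1-benzofuran-5-yl}prop-2-enoate | C[C@@H](CO)[C@@H]1Cc2cc(/C=C/C(=O)OC(C)(C)C)ccc2O1 | intermediate
14 | 4-tert-butoxybenzaldehyde | CC(C)(C)Oc1ccc(C=O)cc1 | starting material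
15 | malonic acid | OC(=O)CC(=O)O | starting material
16 | 2-(4-tert-butoxybenzylidene)malonic acid | CC(C)(C)Oc1ccc(C=C(C(=O)O)C(=O)O)cc1 | intermediate
17 | (2E)-3-(4-tert-butoxyphenyl)prop-2-enoic acid | CC(C)(C)Oc1ccc(/C=C/C(=O)O)cc1 | intermediate
18 | O-[(2E)-3-(4-tert-butoxyphenyl)prop-2-enoyl]-N,N'-dicyclohexylisourea | CC(C)(C)Oc1ccc(/C=C/C(=O)OC(=NC2CCCCC2)NC2CCCCC2)cc1 | intermediate
19 | (2S)-2-[(2S)-5-{(1E)-3-tert-butoxy-3-oxoprop-1-en-1-yl}-2,3-dihydro-1-benzofuran-2-yl]propyl (2E)-3-(4-tert-butoxyphenyl)prop-2-enoate | C[C@@H](COC(=O)/C=C/c1ccc(OC(C)(C)C)cc1)[C@@H]1Cc2cc(/C=C/C(=O)OC(C)(C)C)ccc2O1 | intermediate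
20 | (2E)-3-{(2S)-2-[(2S)-1-{[(2E)-3-(4-hydroxyphenyl)prop-2-enoyl]oxy}propan-2-yl]-2,3-dihydro-1-benzofuran-5-yl}prop-2-enoic acid | C[C@@H](COC(=O)/C=C/c1ccc(O)cc1)[C@@H]1Cc2cc(/C=C/C(=O)O)ccc2O1 | target

**Totals**
Total step count: 11. Longest linear sequence: 10 steps (steps 1–8, 10, 11, from 1 to 20); step 9 is a one-step side branch.

**Three steps most likely to fail, with fallbacks**

Step 5 (ring closure). The hindered, β-branched secondary palladium alkoxide may undergo β-hydride elimination (ketone plus debrominated arene) instead of C–O reductive elimination. The fallback sets out from 8 and comes back at 9, and closes the ring at the sp3 carbon with a phenol oxygen instead of at the aryl carbon. Mitsunobu inversion of 8 with 4-nitrobenzoic acid (PPh3, DIAD, toluene, 0 °C → rt) gives (2R,3S)-1-(2-bromophenyl)-4-[(tert-butyldiphenylsilyl)oxy]-3-methylbutan-2-yl 4-nitrobenzoate F2. Methanolysis (K2CO3, MeOH, rt) gives the epimeric alcohol (2R,3S)-1-(2-bromophenyl)-4-[(tert-butyldiphenylsilyl)oxy]-3-methylbutan-2-ol F3. Bromine–lithium exchange and borate oxidation (n-BuLi 2.3 equiv, THF, −78 °C; B(OMe)3; then NaOH/H2O2, 0 °C) turn the aryl bromide into the phenol 2-{(2R,3S)-4-[(tert-butyldiphenylsilyl)oxy]-2-hydroxy-3-methylbutyl}phenol F4. Mitsunobu cyclodehydration of F4 (PPh3, DIAD, THF, 0 °C → rt) then displaces the activated secondary hydroxyl by the phenol oxygen with a second inversion, giving 9 with the (S) ring centre.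

Step 2 (aldol). The arylacetaldehyde 2 is easily enolised and can self-condense or give a low yield with the boron enolate. The fallback sets out from 2 and comes back at 7, replacing the auxiliary aldol by a reagent-controlled carbonyl crotylation that needs no base. Brown crotylboration with (Z)-crotyldiisopinocampheylborane (from cis-2-butene, n-BuLi/KOt-Bu, (+)-Ipc2BOMe derived from (−)-α-pinene, BF3·OEt2, THF, −78 °C; NaOH/H2O2 work-up) gives the syn homoallylic alcohol (2S,3S)-1-(2-bromophenyl)-3-methylpent-4-en-2-ol F1. Ozonolysis of F1 with reductive work-up (O3, CH2Cl2/MeOH, −78 °C; then NaBH4) converts the vinyl group into CH2OH and delivers diol 7.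

Step 7 (Heck). The bromide sits para to an alkoxy group and is electron-rich, so oxidative addition can be slow and the catalyst may die before conversion is complete. The fallback sets out from 10 and comes back at 12, building the alkene by carbonyl olefination instead. Bromine–lithium exchange and formylation (n-BuLi, THF, −78 °C; then DMF) give (2S)-2-{(2S)-1-[(tert-butyldiphenylsilyl)oxy]propan-2-yl}-2,3-dihydro-1-benzofuran-5-carbaldehyde F5. Horner–Wadsworth–Emmons olefination of F5 with tert-butyl diethylphosphonoacetate (LiCl, DBU, MeCN, rt) gives the (E)-enoate 12.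

**Further compounds**
F1 | step 2 | (2S,3S)-1-(2-bromophenyl)-3-methylpent-4-en-2-ol | C[C@@H](C=C)[C@@H](O)Cc1ccccc1Br
F2 | step 5 | (2R,3S)-1-(2-bromophenyl)-4-[(tert-butyldiphenylsilyl)oxy]-3-methylbutan-2-yl 4-nitrobenzoate | C[C@@H](CO[Si](c1ccccc1)(c1ccccc1)C(C)(C)C)[C@H](OC(=O)c1ccc(cc1)[N+](=O)[O-])Cc1ccccc1Br
F3 | step 5 | (2R,3S)-1-(2-bromophenyl)-4-[(tert-butyldiphenylsilyl)oxy]-3-methylbutan-2-ol | C[C@@H](CO[Si](c1ccccc1)(c1ccccc1)C(C)(C)C)[C@H](O)Cc1ccccc1Br
F4 | step 5 | 2-{(2R,3S)-4-[(tert-butyldiphenylsilyl)oxy]-2-hydroxy-3-methylbutyl}phenol | C[C@@H](CO[Si](c1ccccc1)(c1ccccc1)C(C)(C)C)[C@H](O)Cc1ccccc1O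
F5 | step 7 | (2S)-2-{(2S)-1-[(tert-butyldiphenylsilyl)oxy]propan-2-yl}-2,3-dihydro-1-benzofuran-5-carbaldehyde | C[C@@H](CO[Si](c1ccccc1)(c1ccccc1)C(C)(C)C)[C@@H]1Cc2cc(C=O)ccc2O1
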